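## Retrosynthetic overview

1. Target ⇒ terminal alkyne 13: C15 (CO2H) and C16 (CH3) are added last by a syn methyl-carboxylation of the alkyne, which fixes the 13E geometry.
2. 13 ⇒ tertiary allylic alcohol 12 by an acylative 1,3-transposition (C9–O becomes C7–O-isovaleryl, alkene moves to C8=C9); 12 ⇒ enone 10 by C6 reduction and acetylation.
3. 10 ⇒ enedione 5 plus a C4 alkynyl Grignard reagent (C9–C11 bond), with the ring fusion equilibrated to trans.
4. 5 ⇒ 2,6-dimethyl-1,4-benzoquinone 2 plus 4-methylpenta-1,3-diene 3 by an enantioselective Diels–Alder reaction that desymmetrises the C2v quinone and sets C10; 2 ⇒ 2,6-dimethylphenol 1 by oxidative dearomatisation.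
5. Ring order: ring B comes from the arene; ring A is annulated onto it by the cycloaddition.

Labdane numbering is used in the explanations: C5/C10 ring fusion, C6 (OAc), C7 (O-isovaleryl), C8=C9, side chain C11–C16. In quinone 2 the carbonyl between the two methyl-bearing carbons becomes C9 and the other becomes C6.

Assumption 1: the (R)-configured oxazaborolidinium catalyst is taken to give the (8aS) adduct, as its α-C–H···O pre-transition-state model predicts; if the sense were opposite, the (S)-antipode would be used with no other change.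

Assumption 2: the C9 carbinol configuration created in step 4 is immaterial (C9 becomes sp2 in step 7); it is drawn as the product of attack anti to the angular methyl.

## Route

Step 1
Reactants: 1 2,6-dimethylphenol
Product: 2 2,6-dimethyl-1,4-benzoquinone
Conditions: O2 (1 atm), Co(salen) (5 mol %), DMF, rt
Reagents that add atoms: dioxygen, O=O
Why: Cobalt–salen-catalysed aerobic para-oxidation of a 2,6-disubstituted phenol (phenoxyl radical trapped by O2 at the free para position) is a standard oxidative dearomatisation and gives the symmetric quinone, which has no stereocentre.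

Step 2
Reactants: 2 2,6-dimethyl-1,4-benzoquinone; 3 4-methylpenta-1,3-diene
Product: 4 (4aR,8aS)-2,5,5,8a-tetramethyl-4a,5,8,8a-tetrahydronaphthalene-1,4-dione (cis-fused)
Conditions: (R)-3,3-diphenyl-1-(o-tolyl)tetrahydro-1H,3H-pyrrolo[1,2-c][1,3,2]oxazaborole·HNTf2 (20 mol %), 3 (3 equiv, slow addition), CH2Cl2, −78 → −40 °C
Reagents that add atoms: none
Why: Catalytic enantioselective Diels–Alder reaction of a quinone with a cationic oxazaborolidinium Lewis acid, in which the catalyst binds the unhindered C6 carbonyl syn to the neighbouring vinylic C–H, the CH2 terminus of the diene (largest HOMO coefficient) attacks the activated methyl-bearing β-carbon (future C10) and the CMe2 terminus closes onto the CH carbon (future C5) so that no vicinal quaternary pair arises, and shielding of one face of the symmetry-equivalent C=C bonds sets quaternary C10 while suprafacial addition makes the ring fusion cis (corrected in step 4).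

Step 3
Reactants: 4 cis-fused Diels–Alder adduct
Product: 5 (4aR,8aS)-2,5,5,8a-tetramethyl-4a,5,6,7,8,8a-hexahydronaphthalene-1,4-dione (cis-fused)
Conditions: H2 (3 atm), RhCl(PPh3)3 (5 mol %), benzene, rt
Reagents that add atoms: none
Why: Homogeneous Wilkinson-type hydrogenation reduces the cis-disubstituted ring-A alkene and leaves the trisubstituted, acyl-flanked enedione alkene, which binds rhodium far more slowly, so no stereocentre is touched.

Step 4
Reactants: 5 cis-fused saturated enedione; 6 (4-bromobut-1-yn-1-yl)trimethylsilane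
Product: 10 (4S,4aS,8aS)-4-(but-3-yn-1-yl)-4-hydroxy-3,4a,8,8-tetramethyl-4a,5,6,7,8,8a-hexahydronaphthalen-1(4H)-one (trans-fused), via lithium enolate 7 (not isolated), via enolate alkoxide adduct 8 (not isolated), via silylated hydroxy enone 9 (not isolated)
Conditions: LiN(SiMe3)2 (1.1 equiv), THF, −78 °C; then Me3SiC≡CCH2CH2MgBr (from 6, Mg, THF; 2 equiv), LaCl3·2LiCl (1 equiv), −78 → 0 °C; then MeOH, NaOMe (0.3 equiv), rt; aq NH4Cl
Reagents that add atoms: none
Why: In-situ enolate protection followed by Grignard 1,2-addition, in which the C6 ketone is the only enolisable carbonyl and is masked as its lithium enolate (a vinylogous dienolate would mask it equally), the Lewis-acid-activated Grignard reagent can therefore only add to the non-enolisable C9 ketone, and methanolic methoxide then reprotonates, cleaves the alkynyl C–Si bond and equilibrates C5 (α to the C6 ketone) to the trans-fused 5α-H isomer, which is favoured once C9 is a fully substituted sp3 carbon because the low-strain cis conformer would place a C4 methyl syn-axial to C9.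

Step 5
Reactants: 10 trans-fused 9-hydroxy-7-en-6-one
Product: 11 (1R,4S,4aS,8aS)-4-(but-3-yn-1-yl)-3,4a,8,8-tetramethyl-1,4,4a,5,6,7,8,8a-octahydronaphthalene-1,4-diol (6β-OH)
Conditions: NaBH4, CeCl3·7H2O, MeOH, −40 °C
Reagents that add atoms: none
Why: Luche 1,2-reduction of the enone, in which hydride enters C6 from the α face because the β face is screened by the syn-axial 10-CH3 and 4β-CH3 groups, giving the axial 6β-alcohol.

Step 6
Reactants: 11 6β,9-diol
Product: 12 (1R,4S,4aS,8aS)-4-(but-3-yn-1-yl)-4-hydroxy-3,4a,8,8-tetramethyl-1,4,4a,5,6,7,8,8a-octahydronaphthalen-1-yl acetate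
Conditions: Ac2O (1.5 equiv), DMAP (0.2 equiv), Et3N, CH2Cl2, rt
Reagents that add atoms: acetic anhydride, CC(=O)OC(C)=O
Why: DMAP-catalysed acylation acetylates the secondary allylic 6β-hydroxyl selectively, because the tertiary C9 hydroxyl next to quaternary C10 is too hindered to react, and no stereocentre changes.

Step 7
Reactants: 12 6β-acetoxy tertiary allylic alcohol
Product: 13 (1S,2S,4aS,8aS)-1-acetoxy-4-(but-3-yn-1-yl)-3,4a,8,8-tetramethyl-1,2,4a,5,6,7,8,8a-octahydronaphthalen-2-yl 3-methylbutanoate
Conditions: (Me2CHCH2CO)2O (3 equiv), Sc(OTf)3 (5 mol %), MeCN–CH2Cl2, −20 → 0 °C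
Reagents that add atoms: 3-methylbutanoic anhydride, CC(C)CC(=O)OC(=O)CC(C)C
Why: Lewis-acid-promoted acylative 1,3-allylic transposition (SN1′), in which the tertiary allylic C9–O bond is acylated and ionised to the C7–C8–C9 allyl cation and isovalerate returns at the secondary terminus C7 from the α face, anti to the axial 6β-acetoxy group (or by opening of the cis-acetoxonium ion it can form) and into the pseudo-axial position free of A(1,2) strain with the C8 methyl, so the trans-diaxial 6β,7α-diester with the tetrasubstituted C8=C9 alkene is both the kinetic and the thermodynamic product.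

Step 8
Reactants: 13 6β-acetoxy-7α-isovaleryloxy alkyne
Product: 15 (2E)-5-[(3S,4S,4aS,8aS)-4-acetoxy-2,5,5,8a-tetramethyl-3-(3-methylbutanoyloxy)-3,4,4a,5,6,7,8,8a-octahydronaphthalen-1-yl]-3-methylpent-2-enoic acid (target), via nickelalactone 14 (not isolated)
Conditions: Ni(cod)2 (1.1 equiv), DBU (3 equiv), CO2 (1 atm), THF, 0 °C; then Me2Zn (3 equiv), 0 °C → rt; cold 1 M HCl
Reagents that add atoms: carbon dioxide, O=C=O; dimethylzinc, C[Zn]C
Why: Nickel-mediated alkylative carboxylation of a terminal alkyne, in which oxidative cyclisation of alkyne and CO2 on zerovalent nickel forms the C14–C15 bond at the terminal carbon and transmetalation with Me2Zn followed by reductive elimination delivers methyl to C13 cis to the carboxylate, so syn addition fixes the 13E geometry while the esters are untouched.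

## Compound list

1 | 2,6-dimethylphenol | Cc1cccc(C)c1O | starting material
2 | 2,6-dimethyl-1,4-benzoquinone | CC1=CC(=O)C=C(C)C1=O | intermediate
3 | 4-methylpenta-1,3-diene | CC(C)=CC=C | starting material
4 | (4aR,8aS)-2,5,5,8a-tetramethyl-4a,5,8,8a-tetrahydronaphthalene-1,4-dione (cis-fused, 4a-H and 8a-CH3 syn) | O=C1C=C(C)C(=O)[C@@]2(C)CC=CC(C)(C)[C@@H]12 | intermediate
5 | (4aR,8aS)-2,5,5,8a-tetramethyl-4a,5,6,7,8,8a-hexahydronaphthalene-1,4-dione (cis-fused) | O=C1C=C(C)C(=O)[C@@]2(C)CCCC(C)(C)[C@@H]12 | intermediate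
6 | (4-bromobut-1-yn-1-yl)trimethylsilane | C[Si](C)(C)C#CCCBr | starting material
7 | lithium (4aS)-3,4a,8,8-tetramethyl-4-oxo-4,4a,5,6,7,8-hexahydronaphthalen-1-olate | [Li]OC1=C2C(C)(C)CCC[C@]2(C)C(=O)C(C)=C1 | intermediate (not isolated)
8 | lithium (4S,4aS)-4-(bromomagnesiooxy)-3,4a,8,8-tetramethyl-4-[4-(trimethylsilyl)but-3-yn-1-yl]-4,4a,5,6,7,8-hexahydronaphthalen-1-olate | [Li]OC1=C2C(C)(C)CCC[C@]2(C)[C@](O[Mg]Br)(CCC#C[Si](C)(C)C)C(C)=C1 | intermediate (not isolated)
9 | (4S,4aS)-4-hydroxy-3,4a,8,8-tetramethyl-4-[4-(trimethylsilyl)but-3-yn-1-yl]-4a,5,6,7,8,8a-hexahydronaphthalen-1(4H)-one (C8a epimers, centre left open) | O=C1C=C(C)[C@@](O)(CCC#C[Si](C)(C)C)[C@@]2(C)CCCC(C)(C)C12 | intermediate (not isolated)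
10 | (4S,4aS,8aS)-4-(but-3-yn-1-yl)-4-hydroxy-3,4a,8,8-tetramethyl-4a,5,6,7,8,8a-hexahydronaphthalen-1(4H)-one (trans-fused) | O=C1C=C(C)[C@@](O)(CCC#C)[C@@]2(C)CCCC(C)(C)[C@H]12 | intermediate
11 | (1R,4S,4aS,8aS)-4-(but-3-yn-1-yl)-3,4a,8,8-tetramethyl-1,4,4a,5,6,7,8,8a-octahydronaphthalene-1,4-diol (6β-OH) | O[C@@H]1C=C(C)[C@@](O)(CCC#C)[C@@]2(C)CCCC(C)(C)[C@H]12 | intermediate
12 | (1R,4S,4aS,8aS)-4-(but-3-yn-1-yl)-4-hydroxy-3,4a,8,8-tetramethyl-1,4,4a,5,6,7,8,8a-octahydronaphthalen-1-yl acetate | CC(=O)O[C@@H]1C=C(C)[C@@](O)(CCC#C)[C@@]2(C)CCCC(C)(C)[C@H]12 | intermediate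
13 | (1S,2S,4aS,8aS)-1-acetoxy-4-(but-3-yn-1-yl)-3,4a,8,8-tetramethyl-1,2,4a,5,6,7,8,8a-octahydronaphthalen-2-yl 3-methylbutanoate | CC(=O)O[C@@H]1[C@@H](OC(=O)CC(C)C)C(C)=C(CCC#C)[C@@]2(C)CCCC(C)(C)[C@H]12 | intermediate
14 | oxanickelacyclopentenone (nickelalactone) from 13 and CO2, DBU ligands omitted | CC(=O)O[C@@H]1[C@@H](OC(=O)CC(C)C)C(C)=C(CCC3=CC(=O)O[Ni]3)[C@@]2(C)CCCC(C)(C)[C@H]12 | intermediate (not isolated)
15 | (2E)-5-[(3S,4S,4aS,8aS)-4-acetoxy-2,5,5,8a-tetramethyl-3-(3-methylbutanoyloxy)-3,4,4a,5,6,7,8,8a-octahydronaphthalen-1-yl]-3-methylpent-2-enoic acid (6β-acetoxy-7α-isovaleryloxylabda-8,13E-dien-15-oic acid) | CC(=O)O[C@@H]1[C@@H](OC(=O)CC(C)C)C(C)=C(CC/C(C)=C/C(=O)O)[C@@]2(C)CCCC(C)(C)[C@H]12 | target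

## Step count and risks

Total steps: 8. Longest linear sequence: 8 (from 1).

Steps most likely to fail:

- **Step 2.** The diene is a poor s-cis diene and is prone to cationic polymerisation under the strongly acidic catalyst; enantioselectivity is untested for this pair. Fallback: setting out from 2 and 3, an uncatalysed cycloaddition under high pressure (CH2Cl2, 12 kbar, rt; no Lewis acid) gives the racemic cis-fused adduct F1. This is resolved by preparative chromatography on a chiral stationary phase, and the (4aR,8aS) enantiomer re-enters the route at 4.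

- **Step 4.** Addition to the hindered C9 ketone of an anionic substrate may be slow, and the ring-fusion equilibrium may not be fully on the trans side.

- **Step 7.** Possible failures are E1 loss to dienes, competing ionisation of the allylic 6-acetate of 12, and return of the carboxylate to the β face. Fallback: setting out from 12, oxidative 1,3-transposition with pyridinium chlorochromate [C5H5NH][CrO3Cl] (CH2Cl2, rt; Babler–Dauben) gives the 6β-acetoxy-8-en-7-one F2. NaBH4/CeCl3·7H2O at −78 °C delivers hydride anti to the axial 6β-acetoxy group and gives the 7β-alcohol F3. Mitsunobu esterification with 3-methylbutanoic acid (PPh3, DIAD, toluene) inverts C7 and returns to the route at 13.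

## Further compounds

F1 | step 2 | racemic cis-2,5,5,8a-tetramethyl-4a,5,8,8a-tetrahydronaphthalene-1,4-dione (both enantiomers) | O=C1C=C(C)C(=O)[C@@]2(C)CC=CC(C)(C)[C@@H]12.O=C1C=C(C)C(=O)[C@]2(C)CC=CC(C)(C)[C@H]12
F2 | step 7 | (1S,4aS,8aS)-4-(but-3-yn-1-yl)-3,4a,8,8-tetramethyl-2-oxo-1,2,4a,5,6,7,8,8a-octahydronaphthalen-1-yl acetate | CC(=O)O[C@@H]1C(=O)C(C)=C(CCC#C)[C@@]2(C)CCCC(C)(C)[C@H]12
F3 | step 7 | (1S,2R,4aS,8aS)-4-(but-3-yn-1-yl)-2-hydroxy-3,4a,8,8-tetramethyl-1,2,4a,5,6,7,8,8a-octahydronaphthalen-1-yl acetate | CC(=O)O[C@@H]1[C@H](O)C(C)=C(CCC#C)[C@@]2(C)CCCC(C)(C)[C@H]12
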